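**Retrosynthetic overview** (caryophyllane numbering: ring carbons C1–C11 with C1/C9 at the ring fusion and C10/C11 in the cyclobutane; side chain C12–C16)
1. Target ⇐ 1,4-reduction of a (Z)-cyclononenone; the nine-membered ring is closed last at C4–C5 by intramolecular Ni/Cr coupling of a (Z)-vinyl iodide with an aldehyde, followed by C8 methylenation and oxidation.
2. The C5–C8 keto-aldehyde arm ⇐ a 2-furyl group on the cyclobutane (masked 4-oxobutanoyl unit).
3. The (Z)-diacetate side chain ⇐ reduction of a 3-methyl-5,6-dihydropyran-2-one built at C12 by catalytic asymmetric allylboration, methacrylation and ring-closing metathesis.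
4. The cyclobutane (C1, C9, quaternary C11) ⇐ metal-free amine/squaramide-catalysed formal [2+2] of (E)-4-(furan-2-yl)but-2-enal with methacrolein.
5. Ring order: cyclobutane first, temporary six-membered lactone second, nine-membered carbocycle last.

Assumption: the 4S configuration of the epimerisable α-methyl ketone is the thermodynamically preferred C4 epimer of the trans-fused bicycle (as expected for the isolated natural product), so base equilibration in the last step converges on it.

**Step 1**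
Reactants: 1 furan; 2 allyl bromide
Product: 4 2-allylfuran, via 2-furyllithium 3 (not isolated)
Conditions: n-BuLi, THF, 0 °C; then 2, −78 °C → rt
Reagents that add atoms: none
Why: α-Lithiation of furan followed by SN2 alkylation of the heteroaryllithium with allyl bromide; no stereocenter is formed.

**Step 2**
Reactants: 4 2-allylfuran; 5 (E)-crotonaldehyde
Product: 6 (E)-4-(furan-2-yl)but-2-enal
Conditions: second-generation Hoveyda–Grubbs catalyst (2.5 mol %), 5 (5 equiv), CH2Cl2, 40 °C
Reagents that add atoms: none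
Why: Olefin cross-metathesis of a terminal alkene with excess crotonaldehyde gives the conjugated (E)-enal under thermodynamic control and releases volatile propene.

**Step 3**
Reactants: 6 (E)-4-(furan-2-yl)but-2-enal; 7 methacrolein
Product: 8 (1S,2S,3R)-3-(furan-2-yl)-1-methyl-2-(2-oxoethyl)cyclobutane-1-carbaldehyde
Conditions: 3-{[3,5-bis(trifluoromethyl)phenyl]amino}-4-[(pyrrolidin-2-ylmethyl)amino]cyclobut-3-ene-1,2-dione (20 mol %), 7 (3 equiv), H2O (3 equiv), CH2Cl2, rt
Reagents that add atoms: none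
Why: Proposed new method: amine/squaramide-catalysed cross formal [2+2] of a linear enal with an α-branched enal; the pyrrolidine condenses with 6 (α-branched 7 condenses far more slowly) to give the furan-conjugated dienamine, whose γ-carbon (C9) adds to the β-carbon of squaramide-bound 7 on the catalyst-defined face, and the resulting aldehyde enolate, still held by the squaramide, closes 4-exo-trig onto the β-carbon of the unsaturated iminium (C11–C1) with the furyl and iminium arms trans and the enolate (formyl) arm anti to the iminium arm, so that C9, C1 and the quaternary C11 are set in one operation (catalyst enantiomer chosen for 1S,9R,11S in caryophyllane numbering); the closest known reaction type is the hydrogen-bond-directed dienamine [2+2] of enals with nitroalkenes, including α-substituted nitroalkenes that give a quaternary ring carbon.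

**Step 4**
Reactants: 8 (1S,2S,3R)-3-(furan-2-yl)-1-methyl-2-(2-oxoethyl)cyclobutane-1-carbaldehyde
Product: 9 (1S,2S,3R)-3-(furan-2-yl)-2-[(2Z)-3-iodobut-2-en-1-yl]-1-methylcyclobutane-1-carbaldehyde
Conditions: EtPPh3I, n-BuLi, THF, rt; iodine, −78 °C; NaN(SiMe3)2, −20 °C; then 8 (1.0 equiv), −78 °C
Reagents that add atoms: ethyltriphenylphosphonium iodide, CC[P+](c1ccccc1)(c1ccccc1)c1ccccc1.[I-]; iodine, II
Why: Stork–Zhao Wittig olefination with the α-iodo ylide gives the (Z)-2-iodoalkene (iodine cis to the chain), and at −78 °C with one equivalent it attacks only the unhindered CH2CHO group, not the neopentyl aldehyde on the quaternary carbon.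

**Step 5**
Reactants: 9 (1S,2S,3R)-3-(furan-2-yl)-2-[(2Z)-3-iodobut-2-en-1-yl]-1-methylcyclobutane-1-carbaldehyde; 10 allylboronic acid pinacol ester
Product: 11 (1S)-1-[(1S,2S,3R)-3-(furan-2-yl)-2-[(2Z)-3-iodobut-2-en-1-yl]-1-methylcyclobutyl]but-3-en-1-ol
Conditions: (S)-TRIP phosphoric acid (5 mol %), toluene, −30 → 0 °C; aqueous work-up
Reagents that add atoms: none
Why: Chiral phosphoric acid-catalysed allylboration through a chair transition state delivers the allyl group to the Si face under catalyst control, setting C12 as S.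

**Step 6**
Reactants: 11 (1S)-1-[(1S,2S,3R)-3-(furan-2-yl)-2-[(2Z)-3-iodobut-2-en-1-yl]-1-methylcyclobutyl]but-3-en-1-ol; 12 methacryloyl chloride
Product: 13 (1S)-1-[(1S,2S,3R)-3-(furan-2-yl)-2-[(2Z)-3-iodobut-2-en-1-yl]-1-methylcyclobutyl]but-3-en-1-yl 2-methylprop-2-enoate
Conditions: Et3N, DMAP (10 mol %), CH2Cl2, 0 °C → rt
Reagents that add atoms: none
Why: DMAP-catalysed esterification of the secondary alcohol with the acid chloride; no stereocenter is touched.

**Step 7**
Reactants: 13 (1S)-1-[(1S,2S,3R)-3-(furan-2-yl)-2-[(2Z)-3-iodobut-2-en-1-yl]-1-methylcyclobutyl]but-3-en-1-yl 2-methylprop-2-enoate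
Product: 14 (6S)-6-[(1S,2S,3R)-3-(furan-2-yl)-2-[(2Z)-3-iodobut-2-en-1-yl]-1-methylcyclobutyl]-3-methyl-5,6-dihydro-2H-pyran-2-one
Conditions: second-generation Grubbs catalyst (5 mol %), toluene, 80 °C, 5 mM
Reagents that add atoms: none
Why: Ring-closing metathesis of the terminal alkene with the methacrylate gives the six-membered α-methyl unsaturated lactone, which locks C14=C15 in the required Z geometry; the trisubstituted vinyl iodide and the furan are inert.

**Step 8**
Reactants: 14 (6S)-6-[(1S,2S,3R)-3-(furan-2-yl)-2-[(2Z)-3-iodobut-2-en-1-yl]-1-methylcyclobutyl]-3-methyl-5,6-dihydro-2H-pyran-2-one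
Product: 15 (2Z,5S)-5-[(1S,2S,3R)-3-(furan-2-yl)-2-[(2Z)-3-iodobut-2-en-1-yl]-1-methylcyclobutyl]-2-methylpent-2-ene-1,5-diol
Conditions: i-Bu2AlH (4 equiv), CH2Cl2, −78 → 0 °C; aqueous potassium sodium tartrate (KNaC4H4O6) work-up
Reagents that add atoms: none
Why: Exhaustive 1,2-reduction of the unsaturated lactone by the aluminium hydride opens it to the (Z)-allylic 1,5-diol with retention of alkene geometry and of C12.

**Step 9**
Reactants: 15 (2Z,5S)-5-[(1S,2S,3R)-3-(furan-2-yl)-2-[(2Z)-3-iodobut-2-en-1-yl]-1-methylcyclobutyl]-2-methylpent-2-ene-1,5-diol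
Product: 16 (2Z,5S)-5-[(1S,2S,3R)-3-(furan-2-yl)-2-[(2Z)-3-iodobut-2-en-1-yl]-1-methylcyclobutyl]-2-methylpent-2-ene-1,5-diyl diacetate
Conditions: Ac2O, pyridine, DMAP (10 mol %), CH2Cl2, rt
Reagents that add atoms: acetic anhydride, CC(=O)OC(C)=O
Why: DMAP-catalysed acetylation of both hydroxyl groups installs the two acetates of the target.

**Step 10**
Reactants: 16 (2Z,5S)-5-[(1S,2S,3R)-3-(furan-2-yl)-2-[(2Z)-3-iodobut-2-en-1-yl]-1-methylcyclobutyl]-2-methylpent-2-ene-1,5-diyl diacetate
Product: 18 (2Z,5S)-5-[(1S,2S,3R)-2-[(2Z)-3-iodobut-2-en-1-yl]-1-methyl-3-(4-oxobutanoyl)cyclobutyl]-2-methylpent-2-ene-1,5-diyl diacetate, via Z-4-oxobut-2-enoyl compound 17 (not isolated)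
Conditions: NBS (1.05 equiv), NaHCO3, THF–H2O (4:1), −20 °C; then Hantzsch ester (1.3 equiv), SiO2, rt
Reagents that add atoms: water, O
Why: NBS-mediated oxidative ring opening of the 2-alkylfuran (the most electron-rich π-system present) gives the cis-4-oxo-2-enal, whose doubly activated C=C is reduced by Hantzsch ester transfer hydrogenation to the 1,4-keto aldehyde; C9, now α to a ketone, stays in the more stable trans arrangement.

**Step 11**
Reactants: 18 (2Z,5S)-5-[(1S,2S,3R)-2-[(2Z)-3-iodobut-2-en-1-yl]-1-methyl-3-(4-oxobutanoyl)cyclobutyl]-2-methylpent-2-ene-1,5-diyl diacetate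
Product: 19 (2Z,5S)-5-[(1S,3Z,9R,11S)-5-hydroxy-4,11-dimethyl-8-oxobicyclo[7.2.0]undec-3-en-11-yl]-2-methylpent-2-ene-1,5-diyl diacetate (C5 epimer mixture)
Conditions: CrCl2 (8 equiv), NiCl2 (2 mol %), DMSO–THF (3:1), rt, slow addition to 2 mM; aqueous work-up
Reagents that add atoms: none
Why: Intramolecular Nozaki–Hiyama–Kishi coupling: the vinylchromium species from the (Z)-vinyl iodide adds to the aldehyde and not to the ketone (a six-membered closure onto C8 would need a trans-fused cyclohexene), closing the nine-membered ring with retention of Z geometry; both C5 carbinol epimers are carried on because C5 becomes a carbonyl.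

**Step 12**
Reactants: 19 (2Z,5S)-5-[(1S,3Z,9R,11S)-5-hydroxy-4,11-dimethyl-8-oxobicyclo[7.2.0]undec-3-en-11-yl]-2-methylpent-2-ene-1,5-diyl diacetate (C5 epimer mixture)
Product: 20 (2Z,5S)-5-[(1S,3Z,9R,11S)-5-hydroxy-4,11-dimethyl-8-methylidenebicyclo[7.2.0]undec-3-en-11-yl]-2-methylpent-2-ene-1,5-diyl diacetate (C5 epimer mixture)
Conditions: Zn, CH2Br2, TiCl4, THF–CH2Cl2, 0 °C → rt
Reagents that add atoms: dibromomethane, BrCBr
Why: Non-basic Takai–Lombardo methylenation converts the only ketone (C8) into the exocyclic methylene without epimerising C9 and without touching the acetates or the free hydroxyl.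

**Step 13**
Reactants: 20 (2Z,5S)-5-[(1S,3Z,9R,11S)-5-hydroxy-4,11-dimethyl-8-methylidenebicyclo[7.2.0]undec-3-en-11-yl]-2-methylpent-2-ene-1,5-diyl diacetate (C5 epimer mixture)
Product: 21 (2Z,5S)-5-[(1S,3Z,9R,11S)-4,11-dimethyl-8-methylidene-5-oxobicyclo[7.2.0]undec-3-en-11-yl]-2-methylpent-2-ene-1,5-diyl diacetate
Conditions: Dess–Martin periodinane, CH2Cl2, rt
Reagents that add atoms: none
Why: Dess–Martin oxidation of the allylic alcohol converges both C5 epimers on the (Z)-2-methyl enone.

**Step 14**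
Reactants: 21 (2Z,5S)-5-[(1S,3Z,9R,11S)-4,11-dimethyl-8-methylidene-5-oxobicyclo[7.2.0]undec-3-en-11-yl]-2-methylpent-2-ene-1,5-diyl diacetate
Product: 22 (2Z,5S)-5-[(1S,4S,9R,11S)-4,11-dimethyl-8-methylidene-5-oxobicyclo[7.2.0]undecan-11-yl]-2-methylpent-2-ene-1,5-diyl diacetate
Conditions: [(Ph3P)CuH]6 (0.5 equiv), H2O (3 equiv), degassed benzene, rt; then DBU (0.2 equiv), CH2Cl2, rt
Reagents that add atoms: none
Why: Copper hydride 1,4-reduction (Stryker conjugate reduction) is selective for the enone over the isolated alkenes and the acetates; C4 is formed on protonation of the copper enolate and then brought to the 4S epimer by DBU equilibration under thermodynamic control (see assumption).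

**Compound list**
1 | furan | c1ccoc1 | starting material
2 | allyl bromide | C=CCBr | starting material
3 | 2-furyllithium | [Li]c1ccco1 | intermediate
4 | 2-allylfuran | C=CCc1ccco1 | intermediate
5 | (E)-crotonaldehyde | C/C=C/C=O | starting material
6 | (E)-4-(furan-2-yl)but-2-enal | O=C/C=C/Cc1ccco1 | intermediate
7 | methacrolein | C=C(C)C=O | starting material
8 | (1S,2S,3R)-3-(furan-2-yl)-1-methyl-2-(2-oxoethyl)cyclobutane-1-carbaldehyde | O=CC[C@H]2[C@H](c3ccco3)C[C@]2(C)C=O | intermediate
9 | (1S,2S,3R)-3-(furan-2-yl)-2-[(2Z)-3-iodobut-2-en-1-yl]-1-methylcyclobutane-1-carbaldehyde | C/C(I)=C/C[C@H]2[C@H](c3ccco3)C[C@]2(C)C=O | intermediate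
10 | allylboronic acid pinacol ester | C=CCB1OC(C)(C)C(C)(C)O1 | starting material
11 | (1S)-1-[(1S,2S,3R)-3-(furan-2-yl)-2-[(2Z)-3-iodobut-2-en-1-yl]-1-methylcyclobutyl]but-3-en-1-ol | C/C(I)=C/C[C@H]2[C@H](c3ccco3)C[C@]2(C)[C@H](CC=C)O | intermediate
12 | methacryloyl chloride | C=C(C)C(Cl)=O | starting material
13 | (1S)-1-[(1S,2S,3R)-3-(furan-2-yl)-2-[(2Z)-3-iodobut-2-en-1-yl]-1-methylcyclobutyl]but-3-en-1-yl 2-methylprop-2-enoate | C/C(I)=C/C[C@H]2[C@H](c3ccco3)C[C@]2(C)[C@H](CC=C)OC(=O)C(C)=C | intermediate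
14 | (6S)-6-[(1S,2S,3R)-3-(furan-2-yl)-2-[(2Z)-3-iodobut-2-en-1-yl]-1-methylcyclobutyl]-3-methyl-5,6-dihydro-2H-pyran-2-one | C/C(I)=C/C[C@H]2[C@H](c3ccco3)C[C@]2(C)[C@H](CC=C(C)C4=O)O4 | intermediate
15 | (2Z,5S)-5-[(1S,2S,3R)-3-(furan-2-yl)-2-[(2Z)-3-iodobut-2-en-1-yl]-1-methylcyclobutyl]-2-methylpent-2-ene-1,5-diol | C/C(I)=C/C[C@H]2[C@H](c3ccco3)C[C@]2(C)[C@H](C/C=C(/C)CO)O | intermediate
16 | (2Z,5S)-5-[(1S,2S,3R)-3-(furan-2-yl)-2-[(2Z)-3-iodobut-2-en-1-yl]-1-methylcyclobutyl]-2-methylpent-2-ene-1,5-diyl diacetate | C/C(I)=C/C[C@H]2[C@H](c3ccco3)C[C@]2(C)[C@H](C/C=C(/C)COC(C)=O)OC(C)=O | intermediate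
17 | (2Z,5S)-5-[(1S,2S,3R)-2-[(2Z)-3-iodobut-2-en-1-yl]-1-methyl-3-[(2Z)-4-oxobut-2-enoyl]cyclobutyl]-2-methylpent-2-ene-1,5-diyl diacetate | C/C(I)=C/C[C@H]2[C@H](C(=O)/C=C\C=O)C[C@]2(C)[C@H](C/C=C(/C)COC(C)=O)OC(C)=O | intermediate
18 | (2Z,5S)-5-[(1S,2S,3R)-2-[(2Z)-3-iodobut-2-en-1-yl]-1-methyl-3-(4-oxobutanoyl)cyclobutyl]-2-methylpent-2-ene-1,5-diyl diacetate | C/C(I)=C/C[C@H]2[C@H](C(=O)CCC=O)C[C@]2(C)[C@H](C/C=C(/C)COC(C)=O)OC(C)=O | intermediate
19 | (2Z,5S)-5-[(1S,3Z,9R,11S)-5-hydroxy-4,11-dimethyl-8-oxobicyclo[7.2.0]undec-3-en-11-yl]-2-methylpent-2-ene-1,5-diyl diacetate (C5 epimer mixture) | O=C1CCC(O)/C(C)=C\C[C@H]2[C@H]1C[C@]2(C)[C@H](C/C=C(/C)COC(C)=O)OC(C)=O | intermediate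
20 | (2Z,5S)-5-[(1S,3Z,9R,11S)-5-hydroxy-4,11-dimethyl-8-methylidenebicyclo[7.2.0]undec-3-en-11-yl]-2-methylpent-2-ene-1,5-diyl diacetate (C5 epimer mixture) | C=C1CCC(O)/C(C)=C\C[C@H]2[C@H]1C[C@]2(C)[C@H](C/C=C(/C)COC(C)=O)OC(C)=O | intermediate
21 | (2Z,5S)-5-[(1S,3Z,9R,11S)-4,11-dimethyl-8-methylidene-5-oxobicyclo[7.2.0]undec-3-en-11-yl]-2-methylpent-2-ene-1,5-diyl diacetate | C=C1CCC(=O)/C(C)=C\C[C@H]2[C@H]1C[C@]2(C)[C@H](C/C=C(/C)COC(C)=O)OC(C)=O | intermediate
22 | (2Z,5S)-5-[(1S,4S,9R,11S)-4,11-dimethyl-8-methylidene-5-oxobicyclo[7.2.0]undecan-11-yl]-2-methylpent-2-ene-1,5-diyl diacetate (CNP0244219.2) | C=C1CCC(=O)[C@@H](C)CC[C@H]2[C@H]1C[C@]2(C)[C@H](C/C=C(/C)COC(C)=O)OC(C)=O | target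

**Total step count:** 14. **Longest linear sequence:** 14 steps (furan to target; the route is fully linear).

**The three steps most likely to fail**

Step 3 (the proposed cross [2+2]). The main dangers are closure of the zwitterion at the iminium carbon instead of its β-carbon, which gives the known amine-catalysed [4+2] cyclohexadiene products, and formation of the C11 epimer. The fallback sets out from 6 and comes back at 9, and uses only established reaction classes. Enal 6 is combined with 2-nitropropene under the same squaramide–pyrrolidine catalysis (whichever catalyst enantiomer leads to F1), the acceptor class for which the hydrogen-bond-directed dienamine [2+2] is established, to give 2-[(1S,2S,4R)-4-(furan-2-yl)-2-methyl-2-nitrocyclobutyl]acetaldehyde F1. The tertiary nitro group is then replaced by a one-carbon unit through tin-mediated radical denitration in the presence of tert-butyl isocyanide (Bu3SnH, AIBN, benzene, 80 °C). The cyclobutyl radical is trapped on the face anti to the adjacent C1 side arm, which sets C11 and gives (1S,2S,3R)-3-(furan-2-yl)-1-methyl-2-(2-oxoethyl)cyclobutane-1-carbonitrile F2. Stork–Zhao olefination of F2 exactly as in step 4 gives (1S,2S,3R)-3-(furan-2-yl)-2-[(2Z)-3-iodobut-2-en-1-yl]-1-methylcyclobutane-1-carbonitrile F3. Reduction of the nitrile with i-Bu2AlH (toluene, −78 °C) and mild acidic hydrolysis returns aldehyde 9.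

Step 11 (nine-membered ring closure). Oligomerisation or simple reduction of the vinyl iodide may outrun the strained 9-ring closure onto the aldehyde. The fallback sets out from 18 and comes back at 21, replacing aldehyde addition by a reductive acyl–vinyl coupling that gives the enone directly. Pinnick oxidation of 18 (NaClO2, NaH2PO4, 2-methyl-2-butene) gives the carboxylic acid analogue of 18 F4. 2,2′-Dipyridyl disulfide and PPh3 convert it into the S-pyridin-2-yl thioester analogue of 18 F5. Iron/copper-mediated reductive ketone coupling of the vinyl iodide with the thioester (FeBr2(dppb), CuI, Mn, LiCl, high dilution) closes the ring to the 5,8-dioxo enone F6. Zn/CH2Br2/TiCl4 methylenation of the saturated C8 ketone, which is more reactive than the conjugated C5 carbonyl, then gives 21.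

Step 14 (C4 configuration). The chemoselective reduction itself is reliable, but the sense and size of the thermodynamic preference at C4 are not secured by precedent. The fallback sets out from 21 and comes back at 22, replacing substrate control by catalyst control: asymmetric bioreduction of the α-methyl enone with an ene-reductase of the Old Yellow Enzyme family (NADPH recycled with glucose and glucose dehydrogenase, buffer with co-solvent), screening stereocomplementary enzymes for the one that delivers 4S under non-epimerising conditions. It makes no further compound (none, F0).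

**Further compounds**
F1 | step 3 | 2-[(1S,2S,4R)-4-(furan-2-yl)-2-methyl-2-nitrocyclobutyl]acetaldehyde | O=CC[C@H]2[C@H](c3ccco3)C[C@]2(C)[N+](=O)[O-]
F2 | step 3 | (1S,2S,3R)-3-(furan-2-yl)-1-methyl-2-(2-oxoethyl)cyclobutane-1-carbonitrile | O=CC[C@H]2[C@H](c3ccco3)C[C@]2(C)C#N
F3 | step 3 | (1S,2S,3R)-3-(furan-2-yl)-2-[(2Z)-3-iodobut-2-en-1-yl]-1-methylcyclobutane-1-carbonitrile | C/C(I)=C/C[C@H]2[C@H](c3ccco3)C[C@]2(C)C#N
F4 | step 11 | carboxylic acid analogue of 18 (terminal CHO oxidised to CO2H; 4-oxobutanoic acid on the cyclobutane) | C/C(I)=C/C[C@H]2[C@H](C(=O)CCC(=O)O)C[C@]2(C)[C@H](C/C=C(/C)COC(C)=O)OC(C)=O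
F5 | step 11 | S-pyridin-2-yl thioester analogue of 18 (thioester of F4) | C/C(I)=C/C[C@H]2[C@H](C(=O)CCC(=O)Sc3ccccn3)C[C@]2(C)[C@H](C/C=C(/C)COC(C)=O)OC(C)=O
F6 | step 11 | (2Z,5S)-5-[(1S,3Z,9R,11S)-4,11-dimethyl-5,8-dioxobicyclo[7.2.0]undec-3-en-11-yl]-2-methylpent-2-ene-1,5-diyl diacetate | O=C1CCC(=O)/C(C)=C\C[C@H]2[C@H]1C[C@]2(C)[C@H](C/C=C(/C)COC(C)=O)OC(C)=O
F0 | step 14 | none | none
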